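**Plan**

- Retrosynthesis: the CH2 between C4 and ring B is traced back to a carbinol whose oxygen acylates the C3 side carbon, which gives a cis-fused furofuranone. Then the oxolane C2–C3 bond is cut (carbenoid C–H insertion), then the ring A benzyl ether C–O bond, and last the aldol C–C bond between 2,4,5-trimethoxybenzaldehyde and a succinate.
- Enabling feature: in the oxolane O1–C2(ring A)–C3(CH2OH)–C4(CH2–ring B)–C5H2 all three substituents are cis. The side carbons on C3 and C4 can therefore sit in a γ-lactone fused cis to the oxolane with ring A endo, and C2 is a benzylic ether carbon whose C–H bond lies five atoms from the lactone α-carbon C3.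
- Forward: the lactone ring is made first (auxiliary aldol and lactonisation), the ring A benzyl ether is attached, diazo transfer arms C3, the oxolane closes by C2–C3 insertion, and finally the lactone is opened and the surplus benzylic oxygen removed.
- Stereochemistry: C4 comes from the oxazolidinone-controlled syn-aldol, C3 from the obligatory cis ring fusion, C2 from the endo-selective insertion. The ring B carbinol centre is a relay that is erased at the end.

Key step: step 9

Remark: the target SMILES is read as the (2R,3R,4R), all-cis oxolane; ring A is 3,4,5-trimethoxyphenyl, ring B is 2,4,5-trimethoxyphenyl, and the oxolane locants O1, C2, C3, C4, C5 of the target are used throughout.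

**Route**

Step 1
Reactants: 1 (S)-4-benzyl-1,3-oxazolidin-2-one; 2 methyl 4-chloro-4-oxobutanoate
Product: 3 methyl 4-[(4S)-4-benzyl-2-oxo-1,3-oxazolidin-3-yl]-4-oxobutanoate
Conditions: n-BuLi, THF, −78 °C; then 2, −78 → 0 °C
Reagents that add atoms: none
Why: N-acylation of the lithiated oxazolidinone by the acid chloride is the standard way to an Evans imide, and the methyl ester does not react at this temperature.

Step 2
Reactants: 3 methyl 4-[(4S)-4-benzyl-2-oxo-1,3-oxazolidin-3-yl]-4-oxobutanoate; 4 2,4,5-trimethoxybenzaldehyde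
Product: 6 (4S)-4-benzyl-3-{[(2S,3S)-5-oxo-2-(2,4,5-trimethoxyphenyl)oxolan-3-yl]carbonyl}-1,3-oxazolidin-2-one, via syn-aldol hydroxy ester 5 (not isolated)
Conditions: Bu2BOTf, Et3N, CH2Cl2, −78 → 0 °C; 4, −78 → 0 °C; pH 7 buffer, H2O2, MeOH, 0 °C; PPTS (cat.), CH2Cl2, rt
Reagents that add atoms: none
Why: Evans syn-aldol, in which the Z-dibutylboron enolate (soft enolisation at the imide α-CH2, not at the ester) adds to 4 through a Zimmerman–Traxler chair on the face away from the auxiliary benzyl group, setting the (S)-carbinol and (S)-α centres, after which the new hydroxyl displaces methoxide from the γ-ester to give the 2,3-trans lactone.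

Step 3
Reactants: 6 (4S)-4-benzyl-3-{[(2S,3S)-5-oxo-2-(2,4,5-trimethoxyphenyl)oxolan-3-yl]carbonyl}-1,3-oxazolidin-2-one
Product: 7 (2S,3S)-5-oxo-2-(2,4,5-trimethoxyphenyl)oxolane-3-carboxylic acid
Conditions: LiOH, H2O2, THF/H2O, 0 °C; Na2SO3; HCl to pH 2
Reagents that add atoms: hydrogen peroxide (acting as LiOOH), OO
Why: Hydroperoxide cleavage of the Evans imide, in which the weakly basic and strongly nucleophilic LiOOH attacks the exocyclic carbonyl faster than the α-centre epimerises or the lactone eliminates, and any opened lactone closes again on acidification.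

Step 4
Reactants: 7 (2S,3S)-5-oxo-2-(2,4,5-trimethoxyphenyl)oxolane-3-carboxylic acid
Product: 8 (4R,5S)-4-(hydroxymethyl)-5-(2,4,5-trimethoxyphenyl)oxolan-2-one
Conditions: BH3·SMe2, THF, 0 °C → rt; MeOH
Reagents that add atoms: none
Why: Chemoselective borane reduction of a carboxylic acid, which proceeds through the acyloxyborane much faster than reduction of the γ-lactone and under non-basic conditions that leave both stereocentres untouched.

Step 5
Reactants: 9 3,4,5-trimethoxybenzyl alcohol
Product: 10 3,4,5-trimethoxybenzyl 2,2,2-trichloroacetimidate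
Conditions: Cl3CCN, DBU (cat.), CH2Cl2, 0 °C
Reagents that add atoms: trichloroacetonitrile, N#CC(Cl)(Cl)Cl
Why: Base-catalysed addition of the alcohol to the electron-poor nitrile is the standard trichloroacetimidate formation.

Step 6
Reactants: 8 (4R,5S)-4-(hydroxymethyl)-5-(2,4,5-trimethoxyphenyl)oxolan-2-one; 10 3,4,5-trimethoxybenzyl 2,2,2-trichloroacetimidate
Product: 11 (4R,5S)-4-{[(3,4,5-trimethoxybenzyl)oxy]methyl}-5-(2,4,5-trimethoxyphenyl)oxolan-2-one
Conditions: 10 (1.5 equiv), TfOH (cat.), CH2Cl2, 0 °C
Reagents that add atoms: none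
Why: Acid-catalysed O-benzylation with a trichloroacetimidate, in which the protonated imidate releases trichloroacetamide and the primary alcohol captures the benzylic electrophile without any base that could open or epimerise the lactone.

Step 7
Reactants: 11 (4R,5S)-4-{[(3,4,5-trimethoxybenzyl)oxy]methyl}-5-(2,4,5-trimethoxyphenyl)oxolan-2-one
Product: 12 (4R,5S)-3-(trifluoroacetyl)-4-{[(3,4,5-trimethoxybenzyl)oxy]methyl}-5-(2,4,5-trimethoxyphenyl)oxolan-2-one (C3 undefined, largely enolised; taken on crude)
Conditions: LiN(SiMe3)2, THF, −78 °C; CF3CO2CH2CF3, −78 °C; aq. HCl work-up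
Reagents that add atoms: 2,2,2-trifluoroethyl trifluoroacetate, O=C(OCC(F)(F)F)C(F)(F)F
Why: Claisen-type C-acylation of the lithium lactone enolate with the activated trifluoroacetate turns C3 into a 1,3-dicarbonyl position for diazo transfer, and there is no leaving group β to the enolate that could be eliminated.

Step 8
Reactants: 12 (4R,5S)-3-(trifluoroacetyl)-4-{[(3,4,5-trimethoxybenzyl)oxy]methyl}-5-(2,4,5-trimethoxyphenyl)oxolan-2-one
Product: 13 (4R,5S)-3-diazo-4-{[(3,4,5-trimethoxybenzyl)oxy]methyl}-5-(2,4,5-trimethoxyphenyl)oxolan-2-one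
Conditions: MsN3, Et3N, H2O (1 equiv), MeCN, rt
Reagents that add atoms: methanesulfonyl azide, CS(=O)(=O)N=[N+]=[N-]
Why: Regitz-type deacylative diazo transfer, in which the enolate of the trifluoroacetyl lactone adds to the sulfonyl azide and the adduct fragments into the α-diazo lactone and the N-trifluoroacetyl sulfonamide.

Step 9
Reactants: 13 (4R,5S)-3-diazo-4-{[(3,4,5-trimethoxybenzyl)oxy]methyl}-5-(2,4,5-trimethoxyphenyl)oxolan-2-one
Product: 14 (3S,3aR,6R,6aS)-6-(3,4,5-trimethoxyphenyl)-3-(2,4,5-trimethoxyphenyl)tetrahydro-1H,3H-furo[3,4-c]furan-1-one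
Conditions: Rh2(OAc)4 (2 mol %), CH2Cl2, rt, slow addition of 13
Reagents that add atoms: none
Why: Rh2(OAc)4 expels N2 from 13 to give an electrophilic divalent rhodium carbenoid at C3, which inserts in a concerted three-centre manner into the benzylic ether C–H bond at C2; the closest known type is the dirhodium tetracarboxylate-catalysed 1,5 C–H insertion of α-diazo-γ-butyrolactones into benzylic ether C–H bonds, which gives endo-aryl furofuranones. The oxolane closes by C2–C3 bond formation as a 1,5-insertion, through a chair-like array of C3, C4, C5, O1, C2 and the migrating hydrogen. The new centre C3 (C6a of 14) is dictated by the existing centre C4 (C3a), because a lactone fused to a five-membered ring can only be cis-fused. The new centre C2 (C6) is set in the same transition state, where ring A should point away from the carboxylate ligands of the catalyst, the arrangement that delivers it endo and cis to the lactone carbonyl. The step needs site selectivity over 1,2-hydride shift from C4, attack on the arenes and oxonium ylide formation; the C2–H bond is the only one that is both activated by an ether oxygen and an aryl ring and reachable through a five-membered ring, whereas the ylide would need a four-membered ring and ring B would need a bridged one.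

Step 10
Reactants: 14 (3S,3aR,6R,6aS)-6-(3,4,5-trimethoxyphenyl)-3-(2,4,5-trimethoxyphenyl)tetrahydro-1H,3H-furo[3,4-c]furan-1-one
Product: 15 [(2R,3R,4R)-4-[(S)-hydroxy(2,4,5-trimethoxyphenyl)methyl]-2-(3,4,5-trimethoxyphenyl)oxolan-3-yl]methanol
Conditions: LiAlH4, THF, 0 °C
Reagents that add atoms: none
Why: Hydride reduction of the γ-lactone to the 1,4-diol is faster than enolisation at C3, so the three ring centres are carried over unchanged.

Step 11
Reactants: 15 [(2R,3R,4R)-4-[(S)-hydroxy(2,4,5-trimethoxyphenyl)methyl]-2-(3,4,5-trimethoxyphenyl)oxolan-3-yl]methanol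
Product: 16 [(2R,3R,4R)-2-(3,4,5-trimethoxyphenyl)-4-(2,4,5-trimethoxybenzyl)oxolan-3-yl]methanol
Conditions: Et3SiH (5 equiv), CF3CO2H, CH2Cl2, −20 → 0 °C; then K2CO3, MeOH
Reagents that add atoms: none
Why: Ionic hydrogenation, in which the acid ionises the carbinol next to ring B (cation stabilised by the ortho- and para-methoxy groups) and Et3SiH reduces it irreversibly, so that any furofuran formed by reversible capture by the primary hydroxyl is drained to 16, while the C2–O1 bond next to the less donating ring A should stay intact at low temperature and the basic methanol treatment removes any trifluoroacetate ester.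

**Compound list**

1 | (S)-4-benzyl-1,3-oxazolidin-2-one | O=C1N[C@@H](Cc2ccccc2)CO1 | starting material
2 | methyl 4-chloro-4-oxobutanoate | COC(=O)CCC(Cl)=O | starting material
3 | methyl 4-[(4S)-4-benzyl-2-oxo-1,3-oxazolidin-3-yl]-4-oxobutanoate | COC(=O)CCC(=O)N1[C@@H](Cc2ccccc2)COC1=O | intermediate
4 | 2,4,5-trimethoxybenzaldehyde | COc1cc(OC)c(C=O)cc1OC | starting material
5 | methyl (3S,4S)-3-{[(4S)-4-benzyl-2-oxo-1,3-oxazolidin-3-yl]carbonyl}-4-hydroxy-4-(2,4,5-trimethoxyphenyl)butanoate (syn-aldol hydroxy ester) | O[C@H](c1cc(OC)c(OC)cc1OC)[C@@H](C(=O)N1[C@@H](Cc2ccccc2)COC1=O)CC(=O)OC | intermediate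
6 | (4S)-4-benzyl-3-{[(2S,3S)-5-oxo-2-(2,4,5-trimethoxyphenyl)oxolan-3-yl]carbonyl}-1,3-oxazolidin-2-one | O=C1O[C@H](c2cc(OC)c(OC)cc2OC)[C@@H](C(=O)N2[C@@H](Cc3ccccc3)COC2=O)C1 | intermediate
7 | (2S,3S)-5-oxo-2-(2,4,5-trimethoxyphenyl)oxolane-3-carboxylic acid | O=C1O[C@H](c2cc(OC)c(OC)cc2OC)[C@@H](C(=O)O)C1 | intermediate
8 | (4R,5S)-4-(hydroxymethyl)-5-(2,4,5-trimethoxyphenyl)oxolan-2-one | O=C1O[C@H](c2cc(OC)c(OC)cc2OC)[C@@H](CO)C1 | intermediate
9 | 3,4,5-trimethoxybenzyl alcohol | COc1cc(CO)cc(OC)c1OC | starting material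
10 | 3,4,5-trimethoxybenzyl 2,2,2-trichloroacetimidate | COc1cc(COC(=N)C(Cl)(Cl)Cl)cc(OC)c1OC | intermediate
11 | (4R,5S)-4-{[(3,4,5-trimethoxybenzyl)oxy]methyl}-5-(2,4,5-trimethoxyphenyl)oxolan-2-one | O=C1O[C@H](c2cc(OC)c(OC)cc2OC)[C@@H](COCc2cc(OC)c(OC)c(OC)c2)C1 | intermediate
12 | (4R,5S)-3-(trifluoroacetyl)-4-{[(3,4,5-trimethoxybenzyl)oxy]methyl}-5-(2,4,5-trimethoxyphenyl)oxolan-2-one (C3 undefined) | O=C1O[C@H](c2cc(OC)c(OC)cc2OC)[C@@H](COCc2cc(OC)c(OC)c(OC)c2)C1C(=O)C(F)(F)F | intermediate
13 | (4R,5S)-3-diazo-4-{[(3,4,5-trimethoxybenzyl)oxy]methyl}-5-(2,4,5-trimethoxyphenyl)oxolan-2-one | O=C1O[C@H](c2cc(OC)c(OC)cc2OC)[C@@H](COCc2cc(OC)c(OC)c(OC)c2)C1=[N+]=[N-] | intermediate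
14 | (3S,3aR,6R,6aS)-6-(3,4,5-trimethoxyphenyl)-3-(2,4,5-trimethoxyphenyl)tetrahydro-1H,3H-furo[3,4-c]furan-1-one | O=C1O[C@H](c2cc(OC)c(OC)cc2OC)[C@H]3CO[C@@H](c4cc(OC)c(OC)c(OC)c4)[C@@H]13 | intermediate
15 | [(2R,3R,4R)-4-[(S)-hydroxy(2,4,5-trimethoxyphenyl)methyl]-2-(3,4,5-trimethoxyphenyl)oxolan-3-yl]methanol | O[C@H](c1cc(OC)c(OC)cc1OC)[C@H]1CO[C@@H](c2cc(OC)c(OC)c(OC)c2)[C@H]1CO | intermediate
16 | [(2R,3R,4R)-2-(3,4,5-trimethoxyphenyl)-4-(2,4,5-trimethoxybenzyl)oxolan-3-yl]methanol | COc1cc(OC)c(OC)cc1C[C@H]1CO[C@@H](c2cc(OC)c(OC)c(OC)c2)[C@H]1CO | target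

**Count**

Total steps: 11. Longest linear sequence: 10 steps (steps 1–4 and 6–11, from 1 and 2); step 5 is a one-step side branch.

**Steps most likely to fail**

Step 11. The acid may ionise more than the intended carbinol. Loss of the C2–O1 bond next to ring A would open the oxolane, with C2 epimerisation on re-closure or Friedel–Crafts closure onto ring B. Capture of the ring B cation by the primary hydroxyl could also hold material as a furofuran that is reduced only slowly. The fallback removes the oxygen before the diol exists and sets out from 14. Hydrogenolysis (H2, Pd/C, EtOAc–AcOH, rt) should cleave the acyloxy C–O bond at the ring B benzylic carbon, the most labile benzylic C–O bond present, to give (2R,3S,4R)-2-(3,4,5-trimethoxyphenyl)-4-(2,4,5-trimethoxybenzyl)oxolane-3-carboxylic acid F1. LiAlH4 in THF then reduces the acid and the route is rejoined at 16.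

Step 9. The carbenoid may be diverted by a 1,2-hydride shift from C4 to a butenolide or by attack on the electron-rich arenes, or the insertion may place ring A with insufficient endo preference. The fallback forms the C2–C3 bond by acylation and sets the two centres by hydrogenation; it sets out from 8. Acylation with 3,4,5-trimethoxybenzoyl chloride (Et3N, DMAP cat., CH2Cl2) gives [(2S,3R)-5-oxo-2-(2,4,5-trimethoxyphenyl)oxolan-3-yl]methyl 3,4,5-trimethoxybenzoate F2. LiN(SiMe3)2 (2 equiv, THF, −78 → 0 °C) should move the aroyl group from oxygen to the lactone α-carbon by an intramolecular Claisen condensation through a five-membered cyclic tetrahedral intermediate, giving (4R,5S)-4-(hydroxymethyl)-3-(3,4,5-trimethoxybenzoyl)-5-(2,4,5-trimethoxyphenyl)oxolan-2-one F3. A catalytic amount of p-TsOH in toluene with removal of water closes and dehydrates the hemiketal to (3S,3aR)-6-(3,4,5-trimethoxyphenyl)-3-(2,4,5-trimethoxyphenyl)-3a,4-dihydro-1H,3H-furo[3,4-c]furan-1-one F4. Hydrogenation (H2, Rh/Al2O3, EtOAc) adds both hydrogens syn from the convex face, the only addition that leaves a cis-fused bicycle, which puts ring A endo and returns the route at 14.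

Step 6. The acid catalyst may ionise the lactone C–O bond at the ring B benzylic carbon, promote translactonisation by the free primary hydroxyl, or let the trimethoxybenzyl cation alkylate ring B in a Friedel–Crafts reaction. The fallback replaces the acid-catalysed imidate alkylation by a silver-assisted etherification with a benzylic halide under non-acidic, non-basic conditions; it sets out from 8 and 9. PBr3 in Et2O at 0 °C converts 9 into 3,4,5-trimethoxybenzyl bromide F5. Treatment of 8 with F5 and Ag2O in CH2Cl2 over molecular sieves in the dark should give the ether, and the route is rejoined at 11.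

**Further compounds**

F1 | step 11 | (2R,3S,4R)-2-(3,4,5-trimethoxyphenyl)-4-(2,4,5-trimethoxybenzyl)oxolane-3-carboxylic acid | COc1cc(OC)c(OC)cc1C[C@H]1CO[C@@H](c2cc(OC)c(OC)c(OC)c2)[C@H]1C(=O)O
F2 | step 9 | [(2S,3R)-5-oxo-2-(2,4,5-trimethoxyphenyl)oxolan-3-yl]methyl 3,4,5-trimethoxybenzoate | O=C1O[C@H](c2cc(OC)c(OC)cc2OC)[C@@H](COC(=O)c2cc(OC)c(OC)c(OC)c2)C1
F3 | step 9 | (4R,5S)-4-(hydroxymethyl)-3-(3,4,5-trimethoxybenzoyl)-5-(2,4,5-trimethoxyphenyl)oxolan-2-one (C3 undefined) | O=C1O[C@H](c2cc(OC)c(OC)cc2OC)[C@@H](CO)C1C(=O)c3cc(OC)c(OC)c(OC)c3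
F4 | step 9 | (3S,3aR)-6-(3,4,5-trimethoxyphenyl)-3-(2,4,5-trimethoxyphenyl)-3a,4-dihydro-1H,3H-furo[3,4-c]furan-1-one | O=C1O[C@H](c3cc(OC)c(OC)cc3OC)[C@H]2COC(c3cc(OC)c(OC)c(OC)c3)=C12
F5 | step 6 | 3,4,5-trimethoxybenzyl bromide | COc1cc(CBr)cc(OC)c1OC
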